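**Strategy.** Ring A is cut at C1–C10 and C4–C5 (labdane numbering), which reduces the bicycle to ring B as 2,6-dimethyl-1,4-benzoquinone and to allylidenecyclopropane. One catalytic, enantioselective [4+2] cycloaddition closes ring A and sets both stereocentres. The feature exploited is the cis ring fusion, C10–CH3 and C5–H on the same face, which suprafacial addition across the quinone C5=C10 bond gives directly. Ring B arrives with the C8 and C10 methyls and a C9 oxygen for the chain, and the C4 spirocyclopropane is a latent gem-dimethyl group. The precursors are the commercial quinone and a diene made by one Wittig step; the chain is added by cross-couplings.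

Key step: step 2

**Remarks on the chemistry**

- Locants: labdane-type numbering for the decalin (C1–C10; gem-dimethyl on C4, H on C5, methyls on C8 and C10, chain on C9). The chain carbons are C11–C16 outward from C9, and C13 carries CH2OH. The target is (5R,10S) with C12 cis to C15 across C13=C14 (CIP 13E) and a trans C15=C16 bond.
- Adduct 6 as drawn is (5R,10S) with H-5 and CH3-10 cis, which is the configuration of the target at both centres. Endo or exo approach does not affect it, because neither diene terminus becomes a stereocentre.
- Assumption: the catalyst antipode in step 2 is written as the (R)-α,α-diphenylprolinol-derived one, on the basis of the usual facial preference of this catalyst class for α-C–H-bound quinones and acrylates. The sense is to be confirmed on the first batch; if the antipode of 6 predominates, the (S)-catalyst is used with nothing else changed.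
- C8 in compounds 7–11 is an inconsequential epimer mixture (written without a descriptor) and becomes sp2 in step 7.
- The precursor pair needs no redesign: the C6 carbonyl of the quinone is what steers regiochemistry, and the diene is used in excess as a cold solution because it is volatile and acid-sensitive.

**Route**

Step 1
Reactants: 1 cyclopropyltriphenylphosphonium bromide; 2 acrolein
Product: 4 allylidenecyclopropane, via cyclopropylidene(triphenyl)phosphorane 3 (not isolated)
Conditions: KN(SiMe3)2, diglyme, 0 °C → rt; then 2, −20 °C → rt; product distilled from the pot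
Reagents that add atoms: none
Why: Wittig olefination, in which the non-stabilised cyclopropylidene ylide should add 1,2 to the aldehyde and collapse to the exocyclic alkene, with no stereocentre or alkene geometry at stake because the cyclopropylidene terminus is symmetric.

Step 2
Reactants: 4 allylidenecyclopropane; 5 2,6-dimethyl-1,4-benzoquinone
Product: 6 cis-fused ene-dione adduct, (4a'S,8a'R)-4a',6'-dimethyl-4a',8a'-dihydro-4'H-spiro[cyclopropane-1,1'-naphthalene]-5',8'-dione (labdane locants 5R,10S; ketones at C6 and C9, alkenes C7=C8 and C2=C3, spirocyclopropane at C4)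
Conditions: (R)-α,α-diphenylprolinol-derived B-(o-tolyl)oxazaborolidine (20 mol %), Tf2NH (18 mol %), 4 (2 equiv), CH2Cl2, −78 → −40 °C; Et3N quench, neutral silica
Reagents that add atoms: none
Why: The protonated oxazaborolidine binds the C6 carbonyl of 5, the only one flanked by C–H bonds and not by methyl groups, and the C5–H···O contact holds the C5=C10 bond over one phenyl group, so the reaction is a Lewis-acid-accelerated, concerted but asynchronous Diels–Alder cycloaddition of the kind established for oxazaborolidinium-catalysed additions to 2,6-disubstituted benzoquinones and for alkylidenecyclopropane dienes. Ring A closes as a six-membered ring by intermolecular suprafacial–suprafacial [4+2] addition, the C1–C10 bond forming ahead of C4–C5. C10 and C5 are created together: their cis relationship (methyl and hydrogen on one face) is dictated by suprafacial addition across the planar C5=C10 bond, and their absolute sense by the catalyst, which leaves only one face of that bond open. Regiochemistry is the selectivity that must hold: activation through C6=O makes C10 the electrophilic β-carbon, which pairs with the more nucleophilic unsubstituted diene terminus C1, while the alternative would press the spiro carbon against the methyl-bearing C10. The homotopic C7=C8 bond is left alone because the same catalyst contact activates only one of the two ring double bonds. The strained diene, which reaches the s-cis form easily, should react at a temperature low enough that C5 of the kinetic cis adduct does not epimerise.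

Step 3
Reactants: 6 cis-fused ene-dione adduct
Product: 7 saturated 6,9-dione, the 6',7'-dihydro derivative of 6 (C8 epimers; C2=C3 and cyclopropane intact)
Conditions: Zn, AcOH, rt
Reagents that add atoms: none
Why: Dissolving-metal conjugate reduction of an ene-dione, in which electron transfer to the doubly activated C7=C8 bond and protonation at C7 and C8 should saturate it without involving C5, the isolated ring A alkene or the cyclopropane.

Step 4
Reactants: 7 saturated 6,9-dione
Product: 8 C6 mono-(p-toluenesulfonyl)hydrazone of 7
Conditions: TsNHNH2 (1.05 equiv), MeOH, rt → 40 °C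
Reagents that add atoms: p-toluenesulfonyl hydrazide, Cc1ccc(cc1)S(=O)(=O)NN
Why: Hydrazone condensation, in which the C6 carbonyl with its methylene neighbour should condense far faster than the C9 carbonyl wedged between quaternary C10 and the C8 methine, while the near-neutral medium avoids enolisation toward C5.

Step 5
Reactants: 8 C6 tosylhydrazone
Product: 10 C6-deoxygenated ketone, (4a'S,8a'R)-4a',6'-dimethyl-4a',6',7',8',8a'-pentahydro-4'H-spiro[cyclopropane-1,1'-naphthalen]-5'-one (C9 ketone, C2=C3, spirocyclopropane; C8 epimers), via N-boryl tosylhydrazine 9 (not isolated)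
Conditions: catecholborane, CHCl3, 0 °C → rt; then NaOAc·3H2O, 60 °C
Reagents that add atoms: none
Why: Caglioti-type tosylhydrazone reduction in its catecholborane variant, where hydride transfer to C=N followed by acetate-induced loss of sulfinate and of nitrogen should leave C6 as a methylene, after which C5 can no longer epimerise.

Step 6
Reactants: 10 C6-deoxygenated ketone
Product: 11 (4aR,8aS)-2,5,5,8a-tetramethyloctahydronaphthalen-1(2H)-one (cis-fused; labdane C9 ketone, C8 epimers)
Conditions: H2 (3 atm), PtO2, AcOH, rt
Reagents that add atoms: none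
Why: Heterogeneous hydrogenation and cyclopropane hydrogenolysis over platinum, which should saturate C2=C3 first and then cleave the least hindered distal CH2–CH2 bond of the resulting 1,1-dialkylcyclopropane to unveil the C4 gem-dimethyl group, the hindered C9 ketone reacting much more slowly and no stereocentre being made or touched.

Step 7
Reactants: 11 cis-decalone
Product: 13 (4aR,8aS)-2,5,5,8a-tetramethyl-3,4,4a,5,6,7,8,8a-octahydronaphthalen-1-yl trifluoromethanesulfonate (C8=C9 enol triflate), via lithium enolate 12 (not isolated)
Conditions: LiN(i-Pr)2, THF, −78 → 0 °C; then PhNTf2, 0 °C → rt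
Reagents that add atoms: N-phenylbis(trifluoromethanesulfonimide), O=S(=O)(N(c1ccccc1)S(=O)(=O)C(F)(F)F)C(F)(F)F
Why: Enolate O-sulfonylation, in which C9 can enolise only toward C8 because C10 is quaternary, so a single tetrasubstituted enol triflate should form and the C8 epimer mixture converges.

Step 8
Reactants: 13 enol triflate; 14 tributyl(vinyl)stannane
Product: 15 (4aR,8aS)-1-ethenyl-2,5,5,8a-tetramethyl-3,4,4a,5,6,7,8,8a-octahydronaphthalene (C9-vinyl diene)
Conditions: Pd(PPh3)4 (5 mol %), LiCl, THF, 65 °C
Reagents that add atoms: none
Why: Stille coupling of an alkenyl triflate, where oxidative addition to zerovalent palladium, chloride-assisted transmetalation from tin and reductive elimination should give the 1,3-diene as with related 2,6,6-trimethylcyclohexenyl triflates.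

Step 9
Reactants: 16 but-2-yne-1,4-diol
Product: 18 4-[(tert-butyldimethylsilyl)oxy]but-2-yn-1-ol, via monosodium alkoxide 17 (not isolated)
Conditions: NaH (1.0 equiv), THF, 0 °C → rt; then TBSCl, rt
Reagents that add atoms: tert-butyldimethylsilyl chloride, CC(C)(C)[Si](C)(C)Cl
Why: Alkoxide O-silylation used for monoprotection of a symmetric diol, the sparingly soluble monosodium salt taking up one equivalent of silyl chloride so that one hydroxyl stays free.

Step 10
Reactants: 18 mono-silyl ether
Product: 20 (Z)-4-[(tert-butyldimethylsilyl)oxy]-3-iodobut-2-en-1-ol, via cyclic vinylalanate 19 (not isolated)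
Conditions: NaAlH2(OCH2CH2OCH3)2, THF, 0 °C → rt; EtOAc; then I2, THF, −78 → 0 °C
Reagents that add atoms: iodine, II
Why: Hydroxyl-directed trans-hydroalumination followed by iodinolysis, in which the alkoxyaluminium hydride delivers hydride to the proximal alkyne carbon to give a five-membered vinylalanate whose C–Al bond is replaced by iodine with retention, fixing iodine cis to CH2OH (Z).

Step 11
Reactants: 15 C9-vinyl diene; 20 (Z)-vinyl iodide
Product: 22 (2E)-3-{[(tert-butyldimethylsilyl)oxy]methyl}-5-[(4aR,8aS)-2,5,5,8a-tetramethyl-3,4,4a,5,6,7,8,8a-octahydronaphthalen-1-yl]pent-2-en-1-ol, via B-alkyl-9-borabicyclononane 21 (not isolated)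
Conditions: 9-BBN, THF, 0 °C → rt; then 20, Pd(dppf)Cl2 (5 mol %), AsPh3, Cs2CO3, DMF/H2O, rt
Reagents that add atoms: none
Why: Anti-Markovnikov hydroboration followed by B-alkyl Suzuki–Miyaura coupling, where 9-BBN should add only to the terminal vinyl carbon (the tetrasubstituted C8=C9 bond is inert) and the primary alkylborane should couple with retention of the iodoalkene geometry, so that C12 ends cis to C15 across C13=C14.

Step 12
Reactants: 22 allylic alcohol
Product: 23 (2E)-3-{[(tert-butyldimethylsilyl)oxy]methyl}-5-[(4aR,8aS)-2,5,5,8a-tetramethyl-3,4,4a,5,6,7,8,8a-octahydronaphthalen-1-yl]pent-2-enal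
Conditions: MnO2, CH2Cl2, rt
Reagents that add atoms: none
Why: Allylic alcohol oxidation with activated MnO2, which is selective for the primary allylic hydroxyl under neutral conditions and should leave the silyl ether and the alkene geometry untouched.

Step 13
Reactants: 23 enal; 24 2-(dichloromethyl)-4,4,5,5-tetramethyl-1,3,2-dioxaborolane
Product: 25 (2E,4E)-dienylboronate, tert-butyl(dimethyl)silyl ether of 5-(4,4,5,5-tetramethyl-1,3,2-dioxaborolan-2-yl)-2-{2-[(4aR,8aS)-2,5,5,8a-tetramethyl-3,4,4a,5,6,7,8,8a-octahydronaphthalen-1-yl]ethyl}penta-2,4-dien-1-ol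
Conditions: CrCl2 (8 equiv), LiI, THF, rt, dark
Reagents that add atoms: none
Why: Takai–Utimoto olefination in its boron variant, in which the geminal dichromium species generated from the dihalomethylboronate by divalent chromium should add to the aldehyde and eliminate to the E alkenylboronate, setting the trans C15=C16 bond.

Step 14
Reactants: 25 dienylboronate; 26 4-bromofuran-2(5H)-one
Product: 27 4-[(1E,3E)-4-{[(tert-butyldimethylsilyl)oxy]methyl}-6-[(4aR,8aS)-2,5,5,8a-tetramethyl-3,4,4a,5,6,7,8,8a-octahydronaphthalen-1-yl]hexa-1,3-dien-1-yl]furan-2(5H)-one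
Conditions: Pd(PPh3)4 (5 mol %), CsF, DME, 60 °C
Reagents that add atoms: none
Why: Suzuki–Miyaura coupling, in which the vinylogous acyl bromide should undergo ready oxidative addition and couple with the alkenylboronate with retention at both sp2 carbons under anhydrous fluoride activation that spares the lactone.

Step 15
Reactants: 27 silyl ether
Product: 28 target, 4-[(1E,3E)-4-(hydroxymethyl)-6-[(4aR,8aS)-2,5,5,8a-tetramethyl-3,4,4a,5,6,7,8,8a-octahydronaphthalen-1-yl]hexa-1,3-dien-1-yl]furan-2(5H)-one
Conditions: HF·pyridine, pyridine/THF, 0 °C → rt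
Reagents that add atoms: none
Why: Fluoride-mediated desilylation under buffered conditions, which should cleave the primary allylic silyl ether without opening the butenolide or isomerising the triene.

**Compound list**

1 | cyclopropyltriphenylphosphonium bromide | [Br-].c1ccc(cc1)[P+](c1ccccc1)(c1ccccc1)C1CC1 | starting material
2 | acrolein | C=CC=O | starting material
3 | cyclopropylidene(triphenyl)phosphorane | C1CC1=P(c1ccccc1)(c1ccccc1)c1ccccc1 | intermediate (not isolated)
4 | allylidenecyclopropane | C=CC=C1CC1 | intermediate
5 | 2,6-dimethyl-1,4-benzoquinone | CC1=CC(=O)C=C(C)C1=O | starting material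
6 | cis-fused ene-dione adduct, (4a'S,8a'R)-4a',6'-dimethyl-4a',8a'-dihydro-4'H-spiro[cyclopropane-1,1'-naphthalene]-5',8'-dione | CC1=CC(=O)[C@@H]2C3(CC3)C=CC[C@]2(C)C1=O | intermediate
7 | saturated 6,9-dione, 6',7'-dihydro derivative of 6 (C8 epimer mixture, centre not specified) | CC1CC(=O)[C@@H]2C3(CC3)C=CC[C@]2(C)C1=O | intermediate
8 | C6 mono-tosylhydrazone of 7 (C8 epimers) | CC1CC(=NNS(=O)(=O)c2ccc(C)cc2)[C@@H]2C3(CC3)C=CC[C@]2(C)C1=O | intermediate
9 | N-(1,3,2-benzodioxaborol-2-yl) tosylhydrazine at C6 | CC1CC(N(B2Oc3ccccc3O2)NS(=O)(=O)c2ccc(C)cc2)[C@@H]2C3(CC3)C=CC[C@]2(C)C1=O | intermediate (not isolated)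
10 | C6-deoxygenated spirocyclopropyl ketone (C9 ketone, C2=C3; C8 epimers) | CC1CC[C@@H]2C3(CC3)C=CC[C@]2(C)C1=O | intermediate
11 | (4aR,8aS)-2,5,5,8a-tetramethyloctahydronaphthalen-1(2H)-one, cis-fused (C8 epimers) | CC1CC[C@@H]2C(C)(C)CCC[C@]2(C)C1=O | intermediate
12 | lithium C8=C9 enolate of 11 | CC1=C([O-])[C@@]2(C)CCCC(C)(C)[C@H]2CC1.[Li+] | intermediate (not isolated)
13 | (4aR,8aS)-2,5,5,8a-tetramethyl-3,4,4a,5,6,7,8,8a-octahydronaphthalen-1-yl trifluoromethanesulfonate | CC1=C(OS(=O)(=O)C(F)(F)F)[C@@]2(C)CCCC(C)(C)[C@H]2CC1 | intermediate
14 | tributyl(vinyl)stannane | C=C[Sn](CCCC)(CCCC)CCCC | starting material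
15 | (4aR,8aS)-1-ethenyl-2,5,5,8a-tetramethyl-3,4,4a,5,6,7,8,8a-octahydronaphthalene | CC1=C(C=C)[C@@]2(C)CCCC(C)(C)[C@H]2CC1 | intermediate
16 | but-2-yne-1,4-diol | OCC#CCO | starting material
17 | monosodium alkoxide of 16 | [Na+].[O-]CC#CCO | intermediate (not isolated)
18 | 4-[(tert-butyldimethylsilyl)oxy]but-2-yn-1-ol | OCC#CCO[Si](C)(C)C(C)(C)C | intermediate
19 | sodium cyclic vinylalanate (2,2-bis(2-methoxyethoxy)-1-oxa-2-aluminacyclopent-3-ene carrying CH2OTBS on C3) | [Na+].COCCO[Al-]1(OCCOC)OCC=C1CO[Si](C)(C)C(C)(C)C | intermediate (not isolated)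
20 | (Z)-4-[(tert-butyldimethylsilyl)oxy]-3-iodobut-2-en-1-ol | OC/C=C(\I)CO[Si](C)(C)C(C)(C)C | intermediate
21 | B-alkyl-9-borabicyclononane from 15 (boron on C12) | CC1=C(CCB3C4CCCC3CCC4)[C@@]2(C)CCCC(C)(C)[C@H]2CC1 | intermediate (not isolated)
22 | (2E)-3-{[(tert-butyldimethylsilyl)oxy]methyl}-5-[(4aR,8aS)-2,5,5,8a-tetramethyl-3,4,4a,5,6,7,8,8a-octahydronaphthalen-1-yl]pent-2-en-1-ol | CC1=C(CC/C(CO[Si](C)(C)C(C)(C)C)=C\CO)[C@@]2(C)CCCC(C)(C)[C@H]2CC1 | intermediate
23 | (2E)-enal corresponding to 22 | CC1=C(CC/C(CO[Si](C)(C)C(C)(C)C)=C\C=O)[C@@]2(C)CCCC(C)(C)[C@H]2CC1 | intermediate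
24 | 2-(dichloromethyl)-4,4,5,5-tetramethyl-1,3,2-dioxaborolane | ClC(Cl)B1OC(C)(C)C(C)(C)O1 | starting material
25 | (2E,4E)-dienyl pinacol boronate | CC1=C(CC/C(CO[Si](C)(C)C(C)(C)C)=C\C=C\B3OC(C)(C)C(C)(C)O3)[C@@]2(C)CCCC(C)(C)[C@H]2CC1 | intermediate
26 | 4-bromofuran-2(5H)-one | BrC1=CC(=O)OC1 | starting material
27 | tert-butyldimethylsilyl ether of the target | CC1=C(CC/C(CO[Si](C)(C)C(C)(C)C)=C\C=C\C3=CC(=O)OC3)[C@@]2(C)CCCC(C)(C)[C@H]2CC1 | intermediate
28 | 4-[(1E,3E)-4-(hydroxymethyl)-6-[(4aR,8aS)-2,5,5,8a-tetramethyl-3,4,4a,5,6,7,8,8a-octahydronaphthalen-1-yl]hexa-1,3-dien-1-yl]furan-2(5H)-one | CC1=C(CC/C(=C\C=C\C2=CC(=O)OC2)CO)[C@@]2(C)CCCC(C)(C)[C@H]2CC1 | target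

**Step count and risk**

Total steps: 15. Longest linear sequence: 13 (steps 1–8 and 11–15); steps 9–10 form the two-step side branch.

The three steps most likely to fail:

1. Step 2. The catalyst may discriminate poorly between the two faces of the C5=C10 bond, or the acid-sensitive diene may oligomerise before it adds. Fallback, from 4 and 5: the cycloaddition is run without a chiral catalyst (BF3·OEt2, CH2Cl2, −78 °C, which still activates through the C6 carbonyl and keeps the regiochemistry). The racemic cis adduct is then resolved by preparative chromatography on a chiral stationary phase, and the antipodal adduct F1 is discarded. The route is rejoined at 6.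

2. Step 4. The cis ring fusion may be lost by enolisation of the C6 carbonyl toward C5 during condensation, or condensation may be slow or occur at both carbonyls. Fallback, from 7: NaBH4 in MeOH/CH2Cl2 at −40 °C should reduce only the accessible C6 carbonyl and so remove the enolisable centre at once, giving the C6 carbinol F2. Acylation with O-phenyl chlorothionoformate (pyridine, DMAP, CH2Cl2) gives the O-phenyl thionocarbonate F3. Barton–McCombie deoxygenation (Bu3SnH, AIBN, toluene, 80 °C) then returns the route at 10; the C6 radical is not adjacent to the cyclopropane and should not open it.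

3. Step 6. Hydrogenolysis may take the wrong course while the cyclopropane is still allylic (cleavage of the bond next to the alkene, leading to an ethyl group), or the C9 carbonyl may be over-reduced. Fallback, from 10: the alkene is first saturated by diimide transfer (KO2CN=NCO2K, AcOH, MeOH, rt), which cannot open the ring, to give the saturated spirocyclopropyl ketone F4. The now isolated 1,1-dialkylcyclopropane is then hydrogenolysed (H2, PtO2, AcOH) to rejoin the route at 11. Should the carbonyl be partly reduced in that operation, the C9 carbinol F5 is returned to 11 with Dess–Martin periodinane.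

**Further compounds**

F1 | step 2 | antipodal adduct (ent-6) | CC1=CC(=O)[C@H]2C3(CC3)C=CC[C@@]2(C)C1=O
F2 | step 4 | C6 carbinol of 7 (C6 and C8 epimers) | CC1CC(O)[C@@H]2C3(CC3)C=CC[C@]2(C)C1=O
F3 | step 4 | O-phenyl thionocarbonate of F2 | CC1CC(OC(=S)Oc2ccccc2)[C@@H]2C3(CC3)C=CC[C@]2(C)C1=O
F4 | step 6 | saturated spirocyclopropyl ketone (C2–C3 dihydro derivative of 10) | CC1CC[C@@H]2C3(CC3)CCC[C@]2(C)C1=O
F5 | step 6 | C9 carbinol of 11 | CC1CC[C@@H]2C(C)(C)CCC[C@]2(C)C1O
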